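**Retrosynthetic overview**

- Feature: in ring A the oxygens on C5 and C8 are para, so ring A is carried as a 2,5-dimethoxyaryl ketone, a masked 5,8-quinone. In the unmasked acylquinone the ring CH that becomes C8a (between C8 and C4a) is the β-carbon of both the C5 quinone carbonyl and the C4 ketone.
- Ring C (the only ring made, and the last): O1–C8a, by anodic unmasking of the quinone in 1,3-diketone 12 and closure by the enol oxygen; then 8-O-methylation and 7-O-deallylation.
- C3–C4: aldol addition of the ring B α-methoxy ketone 9 to the ring A aldehyde 3, then oxidation of the carbinol.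
- C2–C1' (aryl Grignard plus methoxyacetyl Weinreb amide) and C4–C4a (Vilsmeier formylation of O-allylated 2,5-dimethoxyphenol); rings A and B are bought as benzenes.

Key step: step 7

Remark: 2,5-dimethoxyphenol is taken as purchasable, and the potential quoted in step 7 is an estimate to be fixed by cyclic voltammetry of 12.

**Step 1**
Reactants: 1 2,5-dimethoxyphenol
Product: 2 2-(allyloxy)-1,4-dimethoxybenzene
Conditions: allyl bromide, K2CO3, acetone, reflux
Reagents that add atoms: allyl bromide, C=CCBr
Why: Williamson ether synthesis, the phenoxide displacing bromide from the primary allylic carbon.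

**Step 2**
Reactants: 2 2-(allyloxy)-1,4-dimethoxybenzene
Product: 3 4-(allyloxy)-2,5-dimethoxybenzaldehyde
Conditions: POCl3, DMF, 0 °C to 60 °C; then aq. NaOAc
Reagents that add atoms: N,N-dimethylformamide, CN(C)C=O (formyl carbon); water, O (aldehyde oxygen)
Why: Vilsmeier–Haack formylation should take the unhindered carbon para to the allyloxy group and ortho to a methoxy group, the most activated site (as in the formylation of 1,2,4-trimethoxybenzene), and the allyl ether is inert to the chloroiminium salt.

**Step 3**
Reactants: 4 4-bromophenol, 5 prenyl bromide (1-bromo-3-methylbut-2-ene)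
Product: 6 1-bromo-4-(3-methylbut-2-enyloxy)benzene
Conditions: K2CO3, acetone, reflux
Reagents that add atoms: none
Why: Williamson ether synthesis, O-alkylation at the primary carbon of the allylic bromide being the normal outcome with K2CO3 in acetone.

**Step 4**
Reactants: 6 1-bromo-4-(3-methylbut-2-enyloxy)benzene, 7 N,2-dimethoxy-N-methylacetamide
Product: 9 2-methoxy-1-[4-(3-methylbut-2-enyloxy)phenyl]ethan-1-one, via arylmagnesium bromide 8 (not isolated)
Conditions: Mg turnings, THF, 40 °C; then 7, THF, 0 °C to rt; sat. aq. NH4Cl
Reagents that add atoms: none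
Why: Grignard formation followed by Weinreb ketone synthesis, in which the chelated tetrahedral adduct holds until work-up and so stops at the ketone, while the prenyl ether is inert to the uncatalysed Grignard reagent.

**Step 5**
Reactants: 9 2-methoxy-1-[4-(3-methylbut-2-enyloxy)phenyl]ethan-1-one, 3 4-(allyloxy)-2,5-dimethoxybenzaldehyde
Product: 11 3-[4-(allyloxy)-2,5-dimethoxyphenyl]-3-hydroxy-2-methoxy-1-[4-(3-methylbut-2-enyloxy)phenyl]propan-1-one (racemic mixture of diastereomers), via lithium enolate 10 (not isolated)
Conditions: LiN(i-Pr)2, THF, −78 °C; then 3, −78 °C; AcOH quench at −78 °C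
Reagents that add atoms: none
Why: Directed lithium enolate aldol addition (the ketone has a single enolisable position and the aldehyde none); the two new stereocentres are left uncontrolled because one is oxidised away in step 6 and the other is lost on enolisation in step 7.

**Step 6**
Reactants: 11 3-[4-(allyloxy)-2,5-dimethoxyphenyl]-3-hydroxy-2-methoxy-1-[4-(3-methylbut-2-enyloxy)phenyl]propan-1-one
Product: 12 1-[4-(allyloxy)-2,5-dimethoxyphenyl]-2-methoxy-3-[4-(3-methylbut-2-enyloxy)phenyl]propane-1,3-dione (racemic, enolisable)
Conditions: Dess–Martin periodinane, CH2Cl2, 0 °C to rt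
Reagents that add atoms: none
Why: Dess–Martin oxidation of the benzylic β-hydroxy ketone to the 1,3-diketone under near-neutral conditions that leave both alkenes and the electron-rich arene alone and avoid retro-aldol cleavage.

**Step 7**
Reactants: 12 1-[4-(allyloxy)-2,5-dimethoxyphenyl]-2-methoxy-3-[4-(3-methylbut-2-enyloxy)phenyl]propane-1,3-dione
Product: 15 7-(allyloxy)-5,8-dihydroxy-3-methoxy-2-[4-(3-methylbut-2-enyloxy)phenyl]-4H-chromen-4-one, via acylquinone 13 (not isolated), via flavone-5,8-quinone 14 (not isolated)
Conditions: divided cell, carbon-felt anode, Pt cathode, LiClO4 (0.1 M), MeCN–H2O (4:1), 0–5 °C, anode held at the first oxidation wave of 12 (estimated +1.3 to +1.5 V vs SCE) until 12 is consumed; current off, rt, 1 h; then aq. Na2S2O4, EtOAc, Ar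
Reagents that add atoms: water, O (the oxygens of the 5- and 8-hydroxyl groups)
Why: Proposed new method: at the first oxidation wave only the 1,2,4-trialkoxyarene of 12 gives up two electrons (ring B, both alkenes and the mainly non-enolised diketone lie higher), water adds ipso at the two methoxy-bearing carbons that stand para to each other and two molecules of methanol leave, which gives the 2-acyl-5-allyloxy-1,4-benzoquinone 13. In 13 the ring CH next to the acyl carbon (the future C8a) is β to the quinone carbonyl that becomes C5 and to the C4 ketone, and the enol oxygen of the diketone (the future O1) adds to it in a 6-endo-trig oxa-Michael closure, also describable as an oxa-6π closure of the dienone, after which tautomerisation aromatises ring A to the 5,8-hydroquinone 15 and ring C is complete. The closest known reaction types are the anodic or (NH4)2Ce(NO3)6 oxidative demethylation of 1,4-dimethoxyarenes to quinones and the conjugate addition of oxygen nucleophiles to the 3-position of 2-acyl-1,4-benzoquinones; their merger in one cell on an enolisable 1,3-diketone is untested. No stereocentre is formed, and the one at C2 of racemic 12 vanishes on enolisation. The step needs chemoselective oxidation, secured by the potential, and C8a-selective C–O bond formation, secured by geometry: the diketone carbon cannot reach the quinone without a four-membered ring, C8a is the only conjugate position the oxygen can span in a six-membered ring, and the high water content lets water rather than the diketone oxygen capture the ipso positions (a mixed ketal formed there would be reopened by water to 13). Because 15 is oxidised more easily than 12, part of it goes on to the flavone-5,8-quinone 14 at the anode, so the anolyte is held without current until 13 has closed and is then reduced with Na2S2O4, which returns 14 to 15.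

**Step 8**
Reactants: 15 7-(allyloxy)-5,8-dihydroxy-3-methoxy-2-[4-(3-methylbut-2-enyloxy)phenyl]-4H-chromen-4-one
Product: 16 7-(allyloxy)-5-hydroxy-3,8-dimethoxy-2-[4-(3-methylbut-2-enyloxy)phenyl]-4H-chromen-4-one
Conditions: MeI (1.2 equiv), K2CO3, degassed acetone, Ar, rt to 40 °C
Reagents that add atoms: iodomethane, CI
Why: Williamson O-methylation that should take only the free 8-hydroxyl, since the 5-hydroxyl is hydrogen-bonded to the C4 carbonyl and is a poor nucleophile, with oxygen excluded to prevent base-promoted autoxidation of the hydroquinone.

**Step 9**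
Reactants: 16 7-(allyloxy)-5-hydroxy-3,8-dimethoxy-2-[4-(3-methylbut-2-enyloxy)phenyl]-4H-chromen-4-one
Product: 17 5,7-dihydroxy-3,8-dimethoxy-2-[4-(3-methylbut-2-enyloxy)phenyl]-4H-chromen-4-one (5,7-dihydroxy-3,8-dimethoxy-4'-prenyloxyflavone)
Conditions: Pd(PPh3)4 (3 mol %), morpholine, THF, rt, Ar
Reagents that add atoms: none
Why: Tsuji–Trost deallylation, in which zerovalent palladium ionises the unsubstituted allyl ether (the acidic 7-oxychromone is a good leaving group) to a π-allyl complex that morpholine traps, while the trisubstituted prenyl alkene binds and ionises much more slowly and should survive at room temperature.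

**Compound list**

1 | 2,5-dimethoxyphenol | COc1ccc(OC)c(O)c1 | starting material
2 | 2-(allyloxy)-1,4-dimethoxybenzene | C=CCOc1cc(OC)ccc1OC | intermediate
3 | 4-(allyloxy)-2,5-dimethoxybenzaldehyde | C=CCOc1cc(OC)c(C=O)cc1OC | intermediate
4 | 4-bromophenol | Oc1ccc(Br)cc1 | starting material
5 | prenyl bromide (1-bromo-3-methylbut-2-ene) | CC(C)=CCBr | starting material
6 | 1-bromo-4-(3-methylbut-2-enyloxy)benzene | CC(C)=CCOc1ccc(Br)cc1 | intermediate
7 | N,2-dimethoxy-N-methylacetamide | COCC(=O)N(C)OC | starting material
8 | [4-(3-methylbut-2-enyloxy)phenyl]magnesium bromide | CC(C)=CCOc1ccc([Mg]Br)cc1 | intermediate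
9 | 2-methoxy-1-[4-(3-methylbut-2-enyloxy)phenyl]ethan-1-one | COCC(=O)c1ccc(OCC=C(C)C)cc1 | intermediate
10 | lithium (Z)-2-methoxy-1-[4-(3-methylbut-2-enyloxy)phenyl]ethen-1-olate | [Li]O/C(=C\OC)c1ccc(OCC=C(C)C)cc1 | intermediate
11 | 3-[4-(allyloxy)-2,5-dimethoxyphenyl]-3-hydroxy-2-methoxy-1-[4-(3-methylbut-2-enyloxy)phenyl]propan-1-one (racemic, mixture of diastereomers) | C=CCOc1cc(OC)c(C(O)C(OC)C(=O)c2ccc(OCC=C(C)C)cc2)cc1OC | intermediate
12 | 1-[4-(allyloxy)-2,5-dimethoxyphenyl]-2-methoxy-3-[4-(3-methylbut-2-enyloxy)phenyl]propane-1,3-dione (racemic, enolisable) | C=CCOc1cc(OC)c(C(=O)C(OC)C(=O)c2ccc(OCC=C(C)C)cc2)cc1OC | intermediate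
13 | 1-[4-(allyloxy)-3,6-dioxocyclohexa-1,4-dien-1-yl]-2-methoxy-3-[4-(3-methylbut-2-enyloxy)phenyl]propane-1,3-dione (racemic, enolisable) | C=CCOC1=CC(=O)C(C(=O)C(OC)C(=O)c2ccc(OCC=C(C)C)cc2)=CC1=O | intermediate
14 | 7-(allyloxy)-3-methoxy-2-[4-(3-methylbut-2-enyloxy)phenyl]-4H-chromene-4,5,8-trione | COC1=C(c2ccc(OCC=C(C)C)cc2)OC2=C(C1=O)C(=O)C=C(OCC=C)C2=O | intermediate
15 | 7-(allyloxy)-5,8-dihydroxy-3-methoxy-2-[4-(3-methylbut-2-enyloxy)phenyl]-4H-chromen-4-one | COc1c(-c2ccc(OCC=C(C)C)cc2)oc2c(O)c(OCC=C)cc(O)c2c1=O | intermediate
16 | 7-(allyloxy)-5-hydroxy-3,8-dimethoxy-2-[4-(3-methylbut-2-enyloxy)phenyl]-4H-chromen-4-one | COc1c(-c2ccc(OCC=C(C)C)cc2)oc2c(OC)c(OCC=C)cc(O)c2c1=O | intermediate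
17 | 5,7-dihydroxy-3,8-dimethoxy-2-[4-(3-methylbut-2-enyloxy)phenyl]-4H-chromen-4-one | COc1c(-c2ccc(OCC=C(C)C)cc2)oc2c(OC)c(O)cc(O)c2c1=O | target

**Step count**

Total steps: 9. Longest linear sequence: 7 steps (steps 1, 2, 5, 6, 7, 8, 9 from compound 1; equally steps 3, 4, 5, 6, 7, 8, 9 from compound 4).

**Steps most likely to fail**

Step 7 (bears the label "Proposed new method:"). What may go wrong:
- further anodic degradation of the easily oxidised hydroquinone product;
- conjugate hydration of the acylquinone before the ring closes;
- capture of the arene radical cation by the diketone oxygen at a methoxy-bearing carbon, which leads toward the 6-oxygenated isomer;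
- acid building up in the anolyte and cleaving the prenyl ether.

The fallback uses known chemistry and separates oxidation from reduction. It sets out from 12 and comes back at 15. (NH4)2Ce(NO3)6 (about 4.5 equiv) in MeCN–H2O at 0 °C should demethylate ring A oxidatively to 13 within minutes, faster than tetravalent cerium attacks the largely non-enolised diketone or the prenyl alkene. Under the excess oxidant 13 is expected to close and to be collected at the quinone level as 14, which is extracted and isolated. If 13 is isolated unclosed, it is stirred with a catalytic amount of NaOAc in degassed THF first. A separate reduction of 14 with aqueous Na2S2O4 in EtOAc under argon gives 15. This fallback makes no compound beyond those in the list (F0).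

Step 9. What may go wrong: loss of selectivity between the two allylic ethers, with zerovalent palladium also ionising the prenyl ether, or slow turnover that invites this on prolonged reaction. The fallback replaces π-allyl chemistry by isomerisation and enol ether hydrolysis. It sets out from 16 and comes back at 17. RhCl(PPh3)3 (5 mol %) with DABCO in EtOH–H2O at reflux should isomerise only the unsubstituted allyl ether, since prenyl ethers are not isomerised under these conditions. This gives 5-hydroxy-3,8-dimethoxy-2-[4-(3-methylbut-2-enyloxy)phenyl]-7-(prop-1-enyloxy)-4H-chromen-4-one F1 as an E/Z mixture. HgCl2 and HgO in acetone–H2O at rt then hydrolyse the enol ether to 17.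

Step 8. What may go wrong: autoxidation of the hydroquinone phenoxide back to the quinone during isolation and basic alkylation, and methylation at O5 as well as O8. The fallback stores the hydroquinone in protected form and releases the phenoxide only in the presence of the electrophile. It sets out from 15 and comes back at 16. Ac2O, pyridine and DMAP in CH2Cl2 at rt convert 15 (taken directly from the dithionite work-up) into the air-stable 7-(allyloxy)-3-methoxy-4-oxo-2-[4-(3-methylbut-2-enyloxy)phenyl]-4H-chromene-5,8-diyl diacetate F2, which can be purified. K2CO3 and MeI in degassed MeOH–THF at rt then methanolyse both acetates; the 8-phenoxide is methylated as it is released, and the 5-hydroxyl returns to its chelate with the C4 carbonyl, giving 16.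

**Further compounds**

F0 | step 7 | none | none
F1 | step 9 | 5-hydroxy-3,8-dimethoxy-2-[4-(3-methylbut-2-enyloxy)phenyl]-7-(prop-1-enyloxy)-4H-chromen-4-one (E/Z mixture) | COc1c(-c2ccc(OCC=C(C)C)cc2)oc2c(OC)c(OC=CC)cc(O)c2c1=O
F2 | step 8 | 7-(allyloxy)-3-methoxy-4-oxo-2-[4-(3-methylbut-2-enyloxy)phenyl]-4H-chromene-5,8-diyl diacetate | COc1c(-c2ccc(OCC=C(C)C)cc2)oc2c(OC(C)=O)c(OCC=C)cc(OC(C)=O)c2c1=O
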